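**Retrosynthetic overview**
1. The target is (5R,6S,6'R)-5,6-epoxy-5,6-dihydro-β,ε-carotene (carotenoid numbering, ε end primed). Two Wittig cuts, at C11'=C12' and C11=C12, give an ε-C15 phosphonium salt, the C10 trienedial C12'–C12 and an epoxy-C15 phosphonium salt.
2. The ε-C15 salt comes from a Julia–Lythgoe olefination (C7'=C8') of (R)-α-cyclogeranyl phenyl sulfone with a C5 acetoxy enal (C8'–C11').
3. The strategy rests on the ε ring C1'–C6' with its C4'=C5' alkene and the single CH stereocentre C6'. It is made by enantioselective proton-initiated C1'–C6' closure of (E)-geranyl phenyl sulfone, itself from geraniol and sodium benzenesulfinate.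
4. The epoxy-C15 salt comes from β-cyclocitral: reduction, asymmetric epoxidation (sets C5 and C6), oxidation, C5 phosphonate homologation (C7=C8), reduction, salt formation.
5. Ring order: the ε ring (step 3) on the main line; the oxirane on the purchased cyclohexene (step 9) on the side branch; the polyene is completed last.

Key step: step 3

Assumption: the sense of induction of the chiral acid in step 3 cannot be predicted with confidence for this substrate. Whichever antipode of the ligand delivers the (R)-sulfone is used.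

**Step 1**
Reactants: 1 geraniol
Product: 2 geranyl bromide, (2E)-1-bromo-3,7-dimethylocta-2,6-diene
Conditions: PBr3 (0.4 equiv), Et2O, −10 → 0 °C
Reagents that add atoms: phosphorus tribromide, BrP(Br)Br
Why: Bromination of a primary allylic alcohol through its bromophosphite (SN2) at low temperature should leave the 2E geometry and the distal alkene untouched.

**Step 2**
Reactants: 2 geranyl bromide; 3 sodium benzenesulfinate
Product: 4 (E)-geranyl phenyl sulfone, {[(2E)-3,7-dimethylocta-2,6-dien-1-yl]sulfonyl}benzene
Conditions: DMF, rt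
Reagents that add atoms: none
Why: S-Alkylation of the ambident sulfinate by the primary allylic bromide (SN2) in a dipolar aprotic solvent should give the linear sulfone with the 2E alkene intact.

**Step 3**
Reactants: 4 (E)-geranyl phenyl sulfone
Product: 5 (R)-α-cyclogeranyl phenyl sulfone, ({[(1R)-2,6,6-trimethylcyclohex-2-en-1-yl]methyl}sulfonyl)benzene
Conditions: 2'-methoxy-1,1'-binaphthalen-2-ol·SnCl4 (preformed, 1.2 equiv) of the enantiomeric series that gives the (R)-sulfone, toluene, −78 °C; aq NaHCO3
Reagents that add atoms: none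
Why: Proposed new method: the SnCl4-bound binaphthol ether is a strong chiral Brønsted acid that should protonate the electron-rich distal C1'=C2' alkene at C2' (Markovnikov), while the C5'=C6' alkene, made electron-poor by the allylic sulfonyl group, is left to act as the internal nucleophile; C6' then attacks the C1' cation through a chair-like fold (6-endo cation–olefin closure of the C1'–C6' ring) and the C5' cation loses H4' to the stannate-bound aryloxide to give the C4'=C5' alkene. The closest known reaction types are the enantioselective proton-initiated polyene cyclisations with tin-activated binaphthol acids of this kind and the racemic protic-acid cyclisation of geranyl sulfones to cyclogeranyl sulfones. The only new stereocentre, C6', is set by the chiral acid, which stays paired with the developing cation and so chooses which enantiotopic face of the C5'=C6' alkene folds onto C1'. The step needs loss of H4' in preference to H6' and the methyl protons; the low temperature, the absence of free protic acid, and the shielding of the tertiary H6' by the gem-dimethyl group and the sulfonylmethyl arm against a bulky base should secure this. Once formed, C6' cannot epimerise under acid, since it can only be lost by isomerisation to the β-isomer; the reaction is an isomerisation with no co-product.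

**Step 4**
Reactants: 5 (R)-α-cyclogeranyl phenyl sulfone; 6 (E)-4-acetoxy-2-methylbut-2-enal
Product: 9 (2E)-3-methyl-5-(phenylsulfonyl)-5-[(1R)-2,6,6-trimethylcyclohex-2-en-1-yl]pent-2-ene-1,4-diyl diacetate (mixture at the two new centres), via lithiated sulfone 7 (not isolated), via lithium alkoxide adduct 8 (not isolated)
Conditions: n-BuLi, THF, −78 °C; 6, −78 °C; Ac2O, −78 °C → rt
Reagents that add atoms: acetic anhydride, CC(=O)OC(C)=O
Why: First stage of the Julia–Lythgoe olefination: the C7' sulfonyl carbanion should add 1,2 to the enal carbonyl much faster than it attacks the ester, and acetylation of the alkoxide in the flask blocks retro-addition; C6' is not acidic and keeps its configuration, and the C7'/C8' centres are left as a mixture because both disappear in step 5.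

**Step 5**
Reactants: 9 β-acetoxy sulfone diacetate
Product: 11 (2E,4E)-3-methyl-5-[(1R)-2,6,6-trimethylcyclohex-2-en-1-yl]penta-2,4-dien-1-ol, via dienyl acetate 10 (not isolated)
Conditions: Na(Hg) (6% Na), Na2HPO4, THF/MeOH, −20 °C; then K2CO3, MeOH, rt
Reagents that add atoms: none
Why: Julia–Lythgoe reductive elimination: electron transfer cleaves the C7'–S bond and the resulting carbanion expels the C8' acetate to give the C7'=C8' alkene, expected E because the intermediate equilibrates to the less hindered trans arrangement, after which carbonate-catalysed methanolysis frees the primary alcohol.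

**Step 6**
Reactants: 11 ε-C15 dienol
Product: 12 triphenyl{(2E,4E)-3-methyl-5-[(1R)-2,6,6-trimethylcyclohex-2-en-1-yl]penta-2,4-dien-1-yl}phosphonium bromide
Conditions: PPh3·HBr, MeOH, rt
Reagents that add atoms: triphenylphosphine hydrobromide, [Br-].c1ccc(cc1)[PH+](c1ccccc1)c1ccccc1
Why: Conversion of an allylic alcohol into its allyltriphenylphosphonium salt (ionisation to the pentadienyl cation and capture by PPh3 at the primary terminus C11') is the standard preparation of C15 Wittig salts and should leave the ε-ring alkene and C6' unchanged.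

**Step 7**
Reactants: 12 ε-C15 phosphonium bromide; 13 (2E,4E,6E)-2,7-dimethylocta-2,4,6-trienedial
Product: 16 (2E,4E,6E,8E,10E,12E)-2,7,11-trimethyl-13-[(1R)-2,6,6-trimethylcyclohex-2-en-1-yl]trideca-2,4,6,8,10,12-hexaenal, via ε-C15 ylide 14 (not isolated), via 8Z aldehyde 15 (not isolated)
Conditions: 13 (3 equiv), NaOMe (slow addition), CH2Cl2/MeOH, 0 °C → rt; then heptane, reflux, dark
Reagents that add atoms: none
Why: Wittig olefination of the semi-stabilised allylic ylide with one formyl group of the excess symmetrical dialdehyde builds C11'=C12'; the new disubstituted alkene should form as an E/Z mixture whose unhindered Z component is converted thermally into the all-E aldehyde.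

**Step 8**
Reactants: 17 β-cyclocitral
Product: 18 β-cyclogeraniol, (2,6,6-trimethylcyclohex-1-en-1-yl)methanol
Conditions: NaBH4, MeOH, 0 °C
Reagents that add atoms: none
Why: 1,2-Reduction of the hindered enal by borohydride gives the allylic alcohol needed as the directing group for step 9.

**Step 9**
Reactants: 18 β-cyclogeraniol
Product: 19 [(1R,6R)-2,2,6-trimethyl-7-oxabicyclo[4.1.0]heptan-1-yl]methanol
Conditions: Ti(OiPr)4 (1.0 equiv), D-(−)-diethyl tartrate (1.2 equiv), t-BuOOH, 4 Å MS, CH2Cl2, −20 °C
Reagents that add atoms: tert-butyl hydroperoxide, CC(C)(C)OO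
Why: Katsuki–Sharpless asymmetric epoxidation: the allylic hydroxyl binds the titanium tartrate complex, which delivers the peroxide oxygen to one face of the tetrasubstituted alkene; D-(−)-diethyl tartrate (the enantiomer that turns geraniol into its (2R,3R)-epoxide) should give the (1R,6R) epoxy alcohol, which sets C5 and C6 of the target together.

**Step 10**
Reactants: 19 epoxy alcohol
Product: 20 (1S,6R)-2,2,6-trimethyl-7-oxabicyclo[4.1.0]heptane-1-carbaldehyde
Conditions: (n-Pr4N)(RuO4) (5 mol%), N-methylmorpholine N-oxide, 4 Å MS, CH2Cl2, rt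
Reagents that add atoms: none
Why: Ley–Griffith oxidation of the primary alcohol stops at the aldehyde under neutral conditions that spare the epoxide; the α-carbon is quaternary, so neither stereocentre can epimerise (the descriptor at C1 changes only through the priority rules).

**Step 11**
Reactants: 20 epoxy aldehyde; 21 ethyl (2E)-4-(diethoxyphosphoryl)-3-methylbut-2-enoate
Product: 23 ethyl (2E,4E)-3-methyl-5-[(1S,6R)-2,2,6-trimethyl-7-oxabicyclo[4.1.0]heptan-1-yl]penta-2,4-dienoate, via phosphonate anion 22 (not isolated)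
Conditions: 21, n-BuLi, THF/DMPU, −78 °C; then 20, −78 → 0 °C
Reagents that add atoms: none
Why: Horner–Wadsworth–Emmons olefination with the vinylogous phosphonate anion, which reacts at its α-carbon with the hindered aldehyde to give the E C7=C8 alkene; the C9=C10 alkene should come out mainly E whatever the geometry of the reagent, because the anion is delocalised, and the minor 9Z ester is removed by chromatography.

**Step 12**
Reactants: 23 epoxy-C15 ester
Product: 24 (2E,4E)-3-methyl-5-[(1S,6R)-2,2,6-trimethyl-7-oxabicyclo[4.1.0]heptan-1-yl]penta-2,4-dien-1-ol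
Conditions: i-Bu2AlH (2.2 equiv), CH2Cl2, −78 °C; aq KNaC4H4O6
Reagents that add atoms: none
Why: 1,2-Reduction of the dienoate to the allylic alcohol by the aluminium hydride at low temperature, conditions under which the epoxide should not be opened.

**Step 13**
Reactants: 24 epoxy-C15 dienol
Product: 26 triphenyl{(2E,4E)-3-methyl-5-[(1S,6R)-2,2,6-trimethyl-7-oxabicyclo[4.1.0]heptan-1-yl]penta-2,4-dien-1-yl}phosphonium bromide, via allylic bromide 25 (not isolated)
Conditions: CBr4, PPh3, 2,6-lutidine, CH2Cl2, −20 → 0 °C; then PPh3, EtOAc, rt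
Reagents that add atoms: carbon tetrabromide, BrC(Br)(Br)Br; triphenylphosphine, c1ccc(cc1)P(c1ccccc1)c1ccccc1
Why: Appel bromination under buffered, acid-free conditions, followed in the same flask by SN2 quaternisation with PPh3, should give the Wittig salt without exposing the acid-labile vinylogous epoxide to HBr.

**Step 14**
Reactants: 16 ε-C25 aldehyde; 26 epoxy-C15 phosphonium bromide
Product: 29 (5R,6S,6'R)-5,6-epoxy-5,6-dihydro-β,ε-carotene (target), via epoxy-C15 ylide 27 (not isolated), via 11Z isomer 28 (not isolated)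
Conditions: NaOMe, CH2Cl2/MeOH, −10 °C → rt, dark; then heptane, reflux, dark; Et3N-deactivated silica
Reagents that add atoms: none
Why: Wittig olefination of the epoxy-C15 ylide with the C25 polyenal forms C11=C12 and completes the C40 chain under basic conditions that the 5,6-epoxide tolerates; the Z component at the new disubstituted alkene is isomerised thermally to the all-E target and no stereocentre is touched.

**Compound list**
1 | geraniol | CC(C)=CCC/C(C)=C/CO | starting material
2 | geranyl bromide | CC(C)=CCC/C(C)=C/CBr | intermediate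
3 | sodium benzenesulfinate | [Na+].[O-]S(=O)c1ccccc1 | starting material
4 | (E)-geranyl phenyl sulfone | CC(C)=CCC/C(C)=C/CS(=O)(=O)c1ccccc1 | intermediate
5 | (R)-α-cyclogeranyl phenyl sulfone | CC1=CCCC(C)(C)[C@H]1CS(=O)(=O)c1ccccc1 | intermediate
6 | (E)-4-acetoxy-2-methylbut-2-enal | O=C/C(C)=C/COC(C)=O | starting material
7 | α-lithio derivative of sulfone 5 | CC1=CCCC(C)(C)[C@H]1C([Li])S(=O)(=O)c1ccccc1 | intermediate
8 | lithium alkoxide adduct of 7 and 6 | CC1=CCCC(C)(C)[C@H]1C(C([O-])/C(C)=C/COC(C)=O)S(=O)(=O)c1ccccc1.[Li+] | intermediate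
9 | (2E)-3-methyl-5-(phenylsulfonyl)-5-[(1R)-2,6,6-trimethylcyclohex-2-en-1-yl]pent-2-ene-1,4-diyl diacetate | CC1=CCCC(C)(C)[C@H]1C(C(OC(C)=O)/C(C)=C/COC(C)=O)S(=O)(=O)c1ccccc1 | intermediate
10 | (2E,4E)-3-methyl-5-[(1R)-2,6,6-trimethylcyclohex-2-en-1-yl]penta-2,4-dien-1-yl acetate | CC1=CCCC(C)(C)[C@H]1/C=C/C(C)=C/COC(C)=O | intermediate
11 | (2E,4E)-3-methyl-5-[(1R)-2,6,6-trimethylcyclohex-2-en-1-yl]penta-2,4-dien-1-ol | CC1=CCCC(C)(C)[C@H]1/C=C/C(C)=C/CO | intermediate
12 | ε-C15 triphenylphosphonium bromide | CC1=CCCC(C)(C)[C@H]1/C=C/C(C)=C/C[P+](c1ccccc1)(c1ccccc1)c1ccccc1.[Br-] | intermediate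
13 | (2E,4E,6E)-2,7-dimethylocta-2,4,6-trienedial | O=C/C(C)=C/C=C/C=C(C)/C=O | starting material
14 | ε-C15 ylide | CC1=CCCC(C)(C)[C@H]1/C=C/C(C)=C/[CH-][P+](c1ccccc1)(c1ccccc1)c1ccccc1 | intermediate
15 | (2E,4E,6E,8Z,10E,12E) isomer of aldehyde 16 | CC1=CCCC(C)(C)[C@H]1/C=C/C(C)=C/C=C\C(C)=C\C=C\C=C(C)\C=O | intermediate
16 | (2E,4E,6E,8E,10E,12E)-2,7,11-trimethyl-13-[(1R)-2,6,6-trimethylcyclohex-2-en-1-yl]trideca-2,4,6,8,10,12-hexaenal | CC1=CCCC(C)(C)[C@H]1/C=C/C(C)=C/C=C/C(C)=C/C=C/C=C(C)/C=O | intermediate
17 | β-cyclocitral | CC1=C(C=O)C(C)(C)CCC1 | starting material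
18 | β-cyclogeraniol | CC1=C(CO)C(C)(C)CCC1 | intermediate
19 | [(1R,6R)-2,2,6-trimethyl-7-oxabicyclo[4.1.0]heptan-1-yl]methanol | OC[C@@]12O[C@]1(C)CCCC2(C)C | intermediate
20 | (1S,6R)-2,2,6-trimethyl-7-oxabicyclo[4.1.0]heptane-1-carbaldehyde | O=C[C@@]12O[C@]1(C)CCCC2(C)C | intermediate
21 | ethyl (2E)-4-(diethoxyphosphoryl)-3-methylbut-2-enoate | CCOC(=O)/C=C(C)/CP(=O)(OCC)OCC | starting material
22 | lithium salt of the anion of phosphonate 21 | CCOC(=O)/C=C(C)/[CH-]P(=O)(OCC)OCC.[Li+] | intermediate
23 | ethyl (2E,4E)-3-methyl-5-[(1S,6R)-2,2,6-trimethyl-7-oxabicyclo[4.1.0]heptan-1-yl]penta-2,4-dienoate | CCOC(=O)/C=C(C)/C=C/[C@@]12O[C@]1(C)CCCC2(C)C | intermediate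
24 | (2E,4E)-3-methyl-5-[(1S,6R)-2,2,6-trimethyl-7-oxabicyclo[4.1.0]heptan-1-yl]penta-2,4-dien-1-ol | OC/C=C(C)/C=C/[C@@]12O[C@]1(C)CCCC2(C)C | intermediate
25 | (1S,6R)-1-[(1E,3E)-5-bromo-3-methylpenta-1,3-dien-1-yl]-2,2,6-trimethyl-7-oxabicyclo[4.1.0]heptane | BrC/C=C(C)/C=C/[C@@]12O[C@]1(C)CCCC2(C)C | intermediate
26 | epoxy-C15 triphenylphosphonium bromide | C(/C=C(C)/C=C/[C@@]12O[C@]1(C)CCCC2(C)C)[P+](c1ccccc1)(c1ccccc1)c1ccccc1.[Br-] | intermediate
27 | epoxy-C15 ylide | [CH-](/C=C(C)/C=C/[C@@]12O[C@]1(C)CCCC2(C)C)[P+](c1ccccc1)(c1ccccc1)c1ccccc1 | intermediate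
28 | (11Z) isomer of the target | CC1=CCCC(C)(C)[C@H]1/C=C/C(C)=C/C=C/C(C)=C/C=C/C=C(C)/C=C\C=C(C)\C=C\[C@@]12O[C@]1(C)CCCC2(C)C | intermediate
29 | (5R,6S,6'R)-5,6-epoxy-5,6-dihydro-β,ε-carotene | CC1=CCCC(C)(C)[C@H]1/C=C/C(C)=C/C=C/C(C)=C/C=C/C=C(C)/C=C/C=C(C)/C=C/[C@@]12O[C@]1(C)CCCC2(C)C | target

**Step count**
Total: 14 steps. Longest linear sequence: 8 steps (steps 1–7, then 14); the epoxy branch (steps 8–13, then 14) is 7 steps.

**Steps most likely to fail**

Step 3 (Proposed new method). The chiral acid may discriminate poorly between the two faces of the C5'=C6' alkene, because the cyclisation ends by proton loss and not by a bound nucleophile. The sulfonyl oxygens may also tie up the Lewis acid and slow protonation, and the proton may be lost from C6' or a methyl group instead of C4'.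
Fallback, from 4 back to 5: 4 is cyclised with concentrated H2SO4 in acetic acid at 0–15 °C, the known racemic protic-acid cyclisation of geranyl sulfones. This should give racemic α-cyclogeranyl phenyl sulfone F1 after removal of the β-isomer by crystallisation or chromatography. F1 is then resolved by preparative chromatography on a cellulose tris(3,5-dimethylphenylcarbamate) phase; the (R)-enantiomer is 5, and (S)-α-cyclogeranyl phenyl sulfone F2 is set aside. Asymmetric induction is replaced by resolution.

Step 4. Addition of the neopentyl-type sulfonyl carbanion to the enal may be slow and reversible, and attack at the acetate or γ-deprotonation of the enal may compete.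
Fallback, from 5 back to 11 (replaces steps 4 and 5): lithiated 5 (compound 7) is alkylated at C7' with the known C5 bromoacetate (E)-4-bromo-3-methylbut-2-enyl acetate (BrC/C(C)=C/COC(C)=O) in THF/DMPU at −78 °C. This should give (2E)-3-methyl-5-(phenylsulfonyl)-5-[(1R)-2,6,6-trimethylcyclohex-2-en-1-yl]pent-2-en-1-yl acetate F3. Treatment with KOMe in MeOH/THF should first methanolyse the acetate to the hydroxy sulfone F4 and then eliminate benzenesulfinate across C7'–C8'. The allylic H8' is the proton removed, so the conjugated E diene 11 is expected. Carbonyl addition with reductive elimination is replaced by alkylation with base-induced dehydrosulfonylation.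

Step 13. The 5,6-epoxide may rearrange to the 5,8-furanoid oxide, or the allylic system may ionise and scramble, during bromide and salt formation. Once the ylide is made in step 14, vinylogous opening of the epoxide is a further risk.
Fallback, from 24 and 16 to 29 (replaces steps 13 and 14): the polarity of the last olefination is reversed so that the epoxide unit is never a halide or a salt. 24 is oxidised with MnO2 in CH2Cl2 to (2E,4E)-3-methyl-5-[(1S,6R)-2,2,6-trimethyl-7-oxabicyclo[4.1.0]heptan-1-yl]penta-2,4-dienal F5. 16 is reduced with NaBH4 in MeOH to the ε-C25 hexaenol F6, which PPh3·HBr in MeOH converts into the ε-C25 triphenylphosphonium bromide F7 (the retinyl-salt type of reaction). NaOMe in CH2Cl2/MeOH then generates the ε-C25 ylide F8 in the presence of F5, and the Wittig reaction should give 29 after the same thermal isomerisation of 28.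

**Further compounds**
F1 | step 3 | racemic α-cyclogeranyl phenyl sulfone | CC1=CCCC(C)(C)C1CS(=O)(=O)c1ccccc1
F2 | step 3 | (S)-α-cyclogeranyl phenyl sulfone | CC1=CCCC(C)(C)[C@@H]1CS(=O)(=O)c1ccccc1
F3 | step 4 | (2E)-3-methyl-5-(phenylsulfonyl)-5-[(1R)-2,6,6-trimethylcyclohex-2-en-1-yl]pent-2-en-1-yl acetate | CC1=CCCC(C)(C)[C@H]1C(C/C(C)=C/COC(C)=O)S(=O)(=O)c1ccccc1
F4 | step 4 | (2E)-3-methyl-5-(phenylsulfonyl)-5-[(1R)-2,6,6-trimethylcyclohex-2-en-1-yl]pent-2-en-1-ol | CC1=CCCC(C)(C)[C@H]1C(C/C(C)=C/CO)S(=O)(=O)c1ccccc1
F5 | step 13 | (2E,4E)-3-methyl-5-[(1S,6R)-2,2,6-trimethyl-7-oxabicyclo[4.1.0]heptan-1-yl]penta-2,4-dienal | O=C/C=C(C)/C=C/[C@@]12O[C@]1(C)CCCC2(C)C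
F6 | step 13 | (2E,4E,6E,8E,10E,12E)-2,7,11-trimethyl-13-[(1R)-2,6,6-trimethylcyclohex-2-en-1-yl]trideca-2,4,6,8,10,12-hexaen-1-ol | CC1=CCCC(C)(C)[C@H]1/C=C/C(C)=C/C=C/C(C)=C/C=C/C=C(C)/CO
F7 | step 13 | ε-C25 triphenylphosphonium bromide | CC1=CCCC(C)(C)[C@H]1/C=C/C(C)=C/C=C/C(C)=C/C=C/C=C(C)/C[P+](c1ccccc1)(c1ccccc1)c1ccccc1.[Br-]
F8 | step 13 | ε-C25 ylide | CC1=CCCC(C)(C)[C@H]1/C=C/C(C)=C/C=C/C(C)=C/C=C/C=C(C)/[CH-][P+](c1ccccc1)(c1ccccc1)c1ccccc1
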